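**Retrosynthetic overview**
- The target is the 5-O-demethylated, O-desilylated form of a 5,6,7-trimethoxyflavone whose ring B carries 3'-OH, 2'-OMe and a 5'-silyloxy group; fluoride and then chelation-directed BCl3 finish the synthesis.
- The plan rests on ring B: the oxygens at C3' and C5' are 1,3-related, and C2' bears OMe and lies between C1' (bonded to C2 of ring C) and C3'. A vinylketene supplying C3', C6', C1', C2' and a siloxyalkyne supplying C4', C5' give exactly this pattern.
- Ring B is cut at C1'–C6', C3'–C4', C5'–C6' and C2'–C3', back to a chromon-2-yl β-methoxyvinyl diazomethyl ketone and triisopropylsilyloxyacetylene (photochemical Wolff shift, (2+2) cycloaddition, 4π opening, 6π closure).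
- The diazo ketone comes from the β-methoxyacrylic acid (acyl chloride plus trimethylsilyldiazomethane). The acid comes from tert-butyl (5,6,7-trimethoxychromon-2-yl)acetate by formylation/O-methylation, and that ester from lateral carboxylation of 5,6,7-trimethoxy-2-methylchromone.
- Ring order: ring A arrives in 2'-hydroxy-4',5',6'-trimethoxyacetophenone, ring C is closed first (Claisen condensation, cyclodehydration), ring B is built last.

Key step: step 7

Assumption: the target has no stereocenter; the enol ether of the β-methoxyacrylate intermediates is taken as E (OMe cis to the chromonyl group), the usual outcome for 2-aryl-3-methoxyacrylates, and the Z isomer would lead to the same phenol.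

**Step 1**
Reactants: 1 2'-hydroxy-4',5',6'-trimethoxyacetophenone
Product: 3 5,6,7-trimethoxy-2-methylchromen-4-one, via β-diketone 2 (not isolated)
Conditions: NaH, EtOAc, THF, reflux; then conc. HCl, MeOH, reflux
Reagents that add atoms: ethyl acetate, CCOC(C)=O
Why: Claisen condensation of the acetophenone enolate with ethyl acetate should give the β-diketone, and acid-catalysed cyclodehydration through the free 2'-OH closes ring C (standard 2-methylchromone synthesis).

**Step 2**
Reactants: 3 5,6,7-trimethoxy-2-methylchromen-4-one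
Product: 4 tert-butyl 2-(5,6,7-trimethoxy-4-oxochromen-2-yl)acetate
Conditions: LiN(SiMe3)2 (2.2 equiv), THF, −78 °C; Boc2O, −78 to 0 °C; aq. NH4Cl
Reagents that add atoms: di-tert-butyl dicarbonate, CC(C)(C)OC(=O)OC(=O)OC(C)(C)C
Why: The 2-methyl group of a chromone is vinylogously acidic, so lateral lithiation gives an extended enolate that should be C-acylated by Boc2O at the exocyclic carbon (lateral lithiation/carboxylation), the second equivalent of base taking up the more acidic product.

**Step 3**
Reactants: 4 tert-butyl 2-(5,6,7-trimethoxy-4-oxochromen-2-yl)acetate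
Product: 6 tert-butyl (E)-3-methoxy-2-(5,6,7-trimethoxy-4-oxochromen-2-yl)prop-2-enoate, via formyl ester enolate 5 (not isolated)
Conditions: NaH, HCO2Me, DMF, 0 °C to rt; then Me2SO4, rt
Reagents that add atoms: methyl formate, COC=O; dimethyl sulfate, COS(=O)(=O)OC
Why: Claisen formylation of the doubly activated methylene followed by O-methylation of the sodium enolate is the standard β-methoxyacrylate construction, and the E isomer (OMe trans to the ester) is the usual, thermodynamically preferred product.

**Step 4**
Reactants: 6 tert-butyl (E)-3-methoxy-2-(5,6,7-trimethoxy-4-oxochromen-2-yl)prop-2-enoate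
Product: 7 (E)-3-methoxy-2-(5,6,7-trimethoxy-4-oxochromen-2-yl)prop-2-enoic acid
Conditions: TFA, CH2Cl2, 0 °C to rt
Reagents that add atoms: none
Why: Acidolysis of the tert-butyl ester (loss of isobutene) frees the acid without hydroxide, which could open the pyranone at C2 or attack the enol ether β-carbon; the pyranone is protonated in TFA, which should protect ring A from tert-butylation.

**Step 5**
Reactants: 7 (E)-3-methoxy-2-(5,6,7-trimethoxy-4-oxochromen-2-yl)prop-2-enoic acid
Product: 9 (E)-1-diazo-4-methoxy-3-(5,6,7-trimethoxy-4-oxochromen-2-yl)but-3-en-2-one, via acyl chloride 8 (not isolated)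
Conditions: 1-chloro-N,N,2-trimethylprop-1-en-1-amine, CH2Cl2, 0 °C to rt; then Me3SiCHN2 (2.2 equiv), MeCN/THF, 0 °C to rt
Reagents that add atoms: trimethylsilyldiazomethane, C[Si](C)(C)C=[N+]=[N-]
Why: Neutral chlorination by the α-chloroenamine gives an acyl chloride without α-hydrogen, which should acylate trimethylsilyldiazomethane with loss of the silyl group (Arndt–Eistert-type diazo ketone synthesis); the donor-substituted trisubstituted alkene is a poor dipolarophile, which should limit pyrazoline formation.

**Step 6**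
Reactants: 10 acetylene
Product: 12 triisopropylsilyloxyacetylene, via lithium ethynolate 11 (not isolated)
Conditions: n-BuLi, THF, −78 °C; LiOOt-Bu (from t-BuOOH and LiN(SiMe3)2), −78 to −20 °C; i-Pr3SiOTf, −78 °C
Reagents that add atoms: tert-butyl hydroperoxide, CC(C)(C)OO; triisopropylsilyl trifluoromethanesulfonate, CC(C)[Si](OS(=O)(=O)C(F)(F)F)(C(C)C)C(C)C
Why: Electrophilic oxygenation of the lithium acetylide by lithium tert-butyl peroxide should give the ynolate, which the bulky silyl triflate silylates on oxygen and not on carbon (Julia-type synthesis of silyl ynol ethers).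

**Step 7**
Reactants: 9 (E)-1-diazo-4-methoxy-3-(5,6,7-trimethoxy-4-oxochromen-2-yl)but-3-en-2-one; 12 triisopropylsilyloxyacetylene
Product: 17 2-[3-hydroxy-2-methoxy-5-(triisopropylsilyloxy)phenyl]-5,6,7-trimethoxychromen-4-one, via vinylketene 13 (not isolated), via vinylcyclobutenone 14 (not isolated), via dienylketene 15 (not isolated), via cyclohexadienone 16 (not isolated)
Conditions: 12 (3 equiv), hν (440 nm LED), ClCH2CH2Cl, rt; then 80 °C
Reagents that add atoms: none
Why: Excitation of the long-wavelength band of the diazo ketone expels N2 and the β-methoxyvinyl group shifts to the former diazo carbon (photochemical Wolff rearrangement, forming C1'–C6') to give vinylketene 13, whose carbonyl carbon is attacked by the nucleophilic CH terminus of 12 so that the (2+2) adduct closes as 3-siloxy-4-vinylcyclobutenone 14 (C3'–C4' and C5'–C6'). On warming, 14 opens by reversible conrotatory four-electron cleavage of its C3'–C6' bond to dienylketene 15, and ring B closes by disrotatory six-electron electrocyclisation in which the ketene carbon bonds to the methoxy-bearing vinyl carbon (C2'–C3'), giving cyclohexadienone 16, which enolises to phenol 17. This is the Danheiser benzannulation in its photochemical Wolff variant with a siloxyalkyne, a known reaction of α-diazo ketones carrying α',β'-unsaturation. No stereocenter survives, since the sp3 carbons of 14 and 16 are lost on aromatisation; the ketene oxygen ends as the free C3'-OH, the alkyne oxygen as C5'-O, and the enol ether carbon as C2'-OMe. The 3',5' relation of the two oxygens depends on the regiochemistry of the (2+2) step, which the polarisation of the ynol silyl ether fixes, and the E enol ether keeps OMe on the outside in the electrocyclisation. Chemoselectivity is sought by irradiating at 440 nm, where the chromone should not absorb, and by using the electron-rich alkyne in excess so that it outcompetes the chromone C2–C3 bond and the product phenol for the ketene.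

**Step 8**
Reactants: 17 2-[3-hydroxy-2-methoxy-5-(triisopropylsilyloxy)phenyl]-5,6,7-trimethoxychromen-4-one
Product: 18 2-(3,5-dihydroxy-2-methoxyphenyl)-5,6,7-trimethoxychromen-4-one
Conditions: Bu4NF, AcOH, THF, 0 °C
Reagents that add atoms: none
Why: Fluoride-induced desilylation of the aryl silyl ether, buffered with acetic acid to keep the phenoxides from oxidising, should leave all methyl ethers untouched.

**Step 9**
Reactants: 18 2-(3,5-dihydroxy-2-methoxyphenyl)-5,6,7-trimethoxychromen-4-one
Product: 19 2-(3,5-dihydroxy-2-methoxyphenyl)-5-hydroxy-6,7-dimethoxychromen-4-one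
Conditions: BCl3 (5 equiv), CH2Cl2, −78 to 0 °C; then aq. HCl, MeOH
Reagents that add atoms: none
Why: BCl3 binds the C4 carbonyl and the peri 5-OMe in a six-membered chelate and chloride removes that methyl only (chelation-controlled demethylation of 5-methoxyflavones), so at low temperature the 6-, 7- and 2'-OMe groups should be kept.

**Compound list**
1 | 2'-hydroxy-4',5',6'-trimethoxyacetophenone | CC(=O)c1c(O)cc(OC)c(OC)c1OC | starting material
2 | 1-(2-hydroxy-4,5,6-trimethoxyphenyl)butane-1,3-dione | CC(=O)CC(=O)c1c(O)cc(OC)c(OC)c1OC | intermediate (not isolated)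
3 | 5,6,7-trimethoxy-2-methylchromen-4-one | Cc1cc(=O)c2c(OC)c(OC)c(OC)cc2o1 | intermediate
4 | tert-butyl 2-(5,6,7-trimethoxy-4-oxochromen-2-yl)acetate | CC(C)(C)OC(=O)Cc1cc(=O)c2c(OC)c(OC)c(OC)cc2o1 | intermediate
5 | tert-butyl 3-hydroxy-2-(5,6,7-trimethoxy-4-oxochromen-2-yl)prop-2-enoate (enol of the α-formyl ester, present as its sodium salt, geometry not fixed) | CC(C)(C)OC(=O)C(=CO)c1cc(=O)c2c(OC)c(OC)c(OC)cc2o1 | intermediate (not isolated)
6 | tert-butyl (E)-3-methoxy-2-(5,6,7-trimethoxy-4-oxochromen-2-yl)prop-2-enoate | CO/C=C(\c1cc(=O)c2c(OC)c(OC)c(OC)cc2o1)C(=O)OC(C)(C)C | intermediate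
7 | (E)-3-methoxy-2-(5,6,7-trimethoxy-4-oxochromen-2-yl)prop-2-enoic acid | CO/C=C(\c1cc(=O)c2c(OC)c(OC)c(OC)cc2o1)C(=O)O | intermediate
8 | (E)-3-methoxy-2-(5,6,7-trimethoxy-4-oxochromen-2-yl)prop-2-enoyl chloride | CO/C=C(\c1cc(=O)c2c(OC)c(OC)c(OC)cc2o1)C(=O)Cl | intermediate (not isolated)
9 | (E)-1-diazo-4-methoxy-3-(5,6,7-trimethoxy-4-oxochromen-2-yl)but-3-en-2-one | CO/C=C(\c1cc(=O)c2c(OC)c(OC)c(OC)cc2o1)C(=O)C=[N+]=[N-] | intermediate
10 | acetylene | C#C | starting material
11 | lithium ethynolate | [Li+].[O-]C#C | intermediate (not isolated)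
12 | triisopropylsilyloxyacetylene | C#CO[Si](C(C)C)(C(C)C)C(C)C | intermediate
13 | (Z)-4-methoxy-3-(5,6,7-trimethoxy-4-oxochromen-2-yl)buta-1,3-dien-1-one | CO/C=C(\c1cc(=O)c2c(OC)c(OC)c(OC)cc2o1)C=C=O | intermediate (not isolated)
14 | 4-[(Z)-2-methoxy-1-(5,6,7-trimethoxy-4-oxochromen-2-yl)ethenyl]-3-(triisopropylsilyloxy)cyclobut-2-en-1-one (racemic) | CO/C=C(\c1cc(=O)c2c(OC)c(OC)c(OC)cc2o1)C1C(=O)C=C1O[Si](C(C)C)(C(C)C)C(C)C | intermediate (not isolated)
15 | (3E,5Z)-6-methoxy-5-(5,6,7-trimethoxy-4-oxochromen-2-yl)-3-(triisopropylsilyloxy)hexa-1,3,5-trien-1-one | O=C=C/C(O[Si](C(C)C)(C(C)C)C(C)C)=C\C(=C\OC)c1cc(=O)c2c(OC)c(OC)c(OC)cc2o1 | intermediate (not isolated)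
16 | 6-methoxy-5-(5,6,7-trimethoxy-4-oxochromen-2-yl)-3-(triisopropylsilyloxy)cyclohexa-2,4-dien-1-one (racemic) | COC1C(=O)C=C(O[Si](C(C)C)(C(C)C)C(C)C)C=C1c1cc(=O)c2c(OC)c(OC)c(OC)cc2o1 | intermediate (not isolated)
17 | 2-[3-hydroxy-2-methoxy-5-(triisopropylsilyloxy)phenyl]-5,6,7-trimethoxychromen-4-one | COc1cc2oc(-c3cc(O[Si](C(C)C)(C(C)C)C(C)C)cc(O)c3OC)cc(=O)c2c(OC)c1OC | intermediate
18 | 2-(3,5-dihydroxy-2-methoxyphenyl)-5,6,7-trimethoxychromen-4-one | COc1cc2oc(-c3cc(O)cc(O)c3OC)cc(=O)c2c(OC)c1OC | intermediate
19 | 2-(3,5-dihydroxy-2-methoxyphenyl)-5-hydroxy-6,7-dimethoxychromen-4-one | COc1cc2oc(-c3cc(O)cc(O)c3OC)cc(=O)c2c(O)c1OC | target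

**Step count**
Total steps: 9. Longest linear sequence: 8 (steps 1 to 5, then 7, 8, 9); step 6 is a one-step side branch.

**Steps most likely to fail**

1. Step 7. The ketene may be lost before it meets the alkyne: the chromone may be excited or undergo photocycloaddition, the ketene may dimerise or acylate the product phenol, or the cyclobutenone may fail to open and recyclise cleanly. The fallback brings ring B in ready-made instead of building it. It sets out from 1 and returns at 18.
   - O-Methylation of commercial 3,5-dibromosalicylaldehyde (MeI, K2CO3, DMF) would give 3,5-dibromo-2-methoxybenzaldehyde F1.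
   - Claisen–Schmidt condensation of 1 with F1 (KOH, EtOH, rt) would give (E)-3-(3,5-dibromo-2-methoxyphenyl)-1-(2-hydroxy-4,5,6-trimethoxyphenyl)prop-2-en-1-one F2.
   - Oxidative cyclisation (catalytic I2, DMSO, 130 °C) would give 2-(3,5-dibromo-2-methoxyphenyl)-5,6,7-trimethoxychromen-4-one F3.
   - Double Miyaura borylation (B2pin2, PdCl2(dppf), KOAc, dioxane, 90 °C) would give 2-[2-methoxy-3,5-bis(4,4,5,5-tetramethyl-1,3,2-dioxaborolan-2-yl)phenyl]-5,6,7-trimethoxychromen-4-one F4.
   - Oxidation (NaBO3·4H2O, THF/H2O, rt) would give 18, which goes on to step 9.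

2. Step 5. The acylation may be overtaken by dipolar cycloaddition of the diazoalkane to the conjugated alkene or the chromone C2–C3 bond, by chlorination at the pyranone carbonyl, or the deactivated acyl chloride may react too slowly. The fallback installs the diazo group by diazo transfer onto a methyl ketone instead of acylating a diazoalkane. It sets out from 3 and returns at 9.
   - Lateral acetylation of 3 (LiN(SiMe3)2, THF, −78 °C; N-methoxy-N-methylacetamide) would give 5,6,7-trimethoxy-2-(2-oxopropyl)chromen-4-one F5.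
   - Methoxymethylenation of its doubly activated methylene (HC(OMe)3, Ac2O, 110 °C) would give (E)-4-methoxy-3-(5,6,7-trimethoxy-4-oxochromen-2-yl)but-3-en-2-one F6; either enol ether isomer would serve.
   - Detrifluoroacetylative diazo transfer (LiN(SiMe3)2, THF, −78 °C; CF3CO2CH2CF3; then MsN3, Et3N, H2O, MeCN, rt) would pass through (E)-1,1,1-trifluoro-6-methoxy-5-(5,6,7-trimethoxy-4-oxochromen-2-yl)hex-5-ene-2,4-dione F7, which is not isolated, and give 9.

3. Step 6. Monolithium acetylide may disproportionate on warming before oxygen transfer, the ynolate may be silylated on carbon to a silylketene, or the volatile, moisture-sensitive alkyne may be lost on isolation. The fallback generates the same ynolate by ester homologation instead of acetylide oxidation. It does not use 10; it sets out from ethyl formate and dibromomethane and rejoins the route at 11.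
   - Dibromomethyllithium (CH2Br2, lithium 2,2,6,6-tetramethylpiperidide, THF, −78 °C) would add to ethyl formate to give lithium 2,2-dibromo-1-ethoxyethan-1-olate F8.
   - Collapse of F8 and deprotonation (LiN(SiMe3)2) would give lithium 2,2-dibromoethen-1-olate F9.
   - Bromine–lithium exchange (n-BuLi, −78 to 0 °C) and 1,2-hydrogen shift would give 11, which is silylated with i-Pr3SiOTf as in step 6 to give 12.

**Further compounds**
F1 | step 7 | 3,5-dibromo-2-methoxybenzaldehyde | COc1c(Br)cc(Br)cc1C=O
F2 | step 7 | (E)-3-(3,5-dibromo-2-methoxyphenyl)-1-(2-hydroxy-4,5,6-trimethoxyphenyl)prop-2-en-1-one | COc1cc(O)c(C(=O)/C=C/c2cc(Br)cc(Br)c2OC)c(OC)c1OC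
F3 | step 7 | 2-(3,5-dibromo-2-methoxyphenyl)-5,6,7-trimethoxychromen-4-one | COc1cc2oc(-c3cc(Br)cc(Br)c3OC)cc(=O)c2c(OC)c1OC
F4 | step 7 | 2-[2-methoxy-3,5-bis(4,4,5,5-tetramethyl-1,3,2-dioxaborolan-2-yl)phenyl]-5,6,7-trimethoxychromen-4-one | COc1cc2oc(-c3cc(B4OC(C)(C)C(C)(C)O4)cc(B4OC(C)(C)C(C)(C)O4)c3OC)cc(=O)c2c(OC)c1OC
F5 | step 5 | 5,6,7-trimethoxy-2-(2-oxopropyl)chromen-4-one | CC(=O)Cc1cc(=O)c2c(OC)c(OC)c(OC)cc2o1
F6 | step 5 | (E)-4-methoxy-3-(5,6,7-trimethoxy-4-oxochromen-2-yl)but-3-en-2-one | CO/C=C(\c1cc(=O)c2c(OC)c(OC)c(OC)cc2o1)C(C)=O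
F7 | step 5 | (E)-1,1,1-trifluoro-6-methoxy-5-(5,6,7-trimethoxy-4-oxochromen-2-yl)hex-5-ene-2,4-dione | CO/C=C(\c1cc(=O)c2c(OC)c(OC)c(OC)cc2o1)C(=O)CC(=O)C(F)(F)F
F8 | step 6 | lithium 2,2-dibromo-1-ethoxyethan-1-olate | [Li+].CCOC([O-])C(Br)Br
F9 | step 6 | lithium 2,2-dibromoethen-1-olate | [Li+].[O-]C=C(Br)Br
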